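**Strategy.** The target is cut at the biaryl bond (Suzuki) into an olivil-type oxolane and a cycloolivil-type tetralin, both grown from one iodoalkene. Everything rests on reading the oxolane's tertiary carbinol C4 (OH, benzyl), flanked by C3–CH2OH and C2–aryl, as a Baeyer–Villiger-masked 4-formyl group: then the ring is a Prins–pinacol product. An aryl aldehyde and an (S)-allylic 1,2-diol first close a six-membered oxan-4-yl cation (C2–C3 bond), which contracts by 1,2-shift of C5 to the oxolane, setting C2, C3 and C4 in one operation from either acetal epimer. The precursor is an acyclic (E)-pentenediol acetate.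

Key step: step 6

Remark: oxolane atoms are numbered O1, C2 (aryl), C3 (CH2O), C4 (quaternary), C5 (CH2) in the discussion; compound names use IUPAC locants.
Remark (assumption): in the chair Prins transition state the boron-bound carbinol oxygen is taken as pseudo-axial, so that H and not O eclipses the benzyl group on the neighbouring alkene carbon; on this basis the (S)-diol, from (R)-glyceraldehyde acetonide, is chosen.
Remark: 6, 11 and 17 are taken as catalogue compounds.

Step 1
Reactants: 1 (R)-2,2-dimethyl-1,3-dioxolane-4-carbaldehyde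
Product: 2 (4S)-4-ethynyl-2,2-dimethyl-1,3-dioxolane
Conditions: dimethyl (1-diazo-2-oxopropyl)phosphonate, K2CO3, MeOH, 0 °C → rt
Reagents that add atoms: Ohira–Bestmann reagent, COP(=O)(OC)C(=[N+]=[N-])C(C)=O
Why: Seyferth–Gilbert homologation under Ohira–Bestmann conditions should give the terminal alkyne without touching the α-alkoxy stereocentre (the descriptor changes from R to S only through CIP priorities).

Step 2
Reactants: 2 (4S)-4-ethynyl-2,2-dimethyl-1,3-dioxolane
Product: 3 3-[(4S)-2,2-dimethyl-1,3-dioxolan-4-yl]prop-2-yn-1-ol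
Conditions: n-BuLi, THF, −78 °C; (CH2O)n, −78 °C → rt; aq. NH4Cl
Reagents that add atoms: paraformaldehyde (as formaldehyde), C=O
Why: Addition of the lithium acetylide to formaldehyde should give the propargylic alcohol that is needed to direct the next step.

Step 3
Reactants: 3 3-[(4S)-2,2-dimethyl-1,3-dioxolan-4-yl]prop-2-yn-1-ol
Product: 5 (2Z)-3-[(4R)-2,2-dimethyl-1,3-dioxolan-4-yl]-3-iodoprop-2-en-1-ol, via alkenylalanate 4 (not isolated)
Conditions: Red-Al, THF, 0 °C → rt; then I2, THF, −78 → 0 °C; Rochelle salt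
Reagents that add atoms: iodine, II
Why: Hydroxyl-directed trans-hydroalumination should place aluminium on the distal alkyne carbon in a five-membered oxa-aluminacycle, and iodinolysis with retention should give the (Z)-3-iodoallylic alcohol, which fixes the alkene geometry for the key step.

Step 4
Reactants: 5 (2Z)-3-[(4R)-2,2-dimethyl-1,3-dioxolan-4-yl]-3-iodoprop-2-en-1-ol; 6 2-(benzyloxy)-4-(chloromethyl)-1-methoxybenzene
Product: 8 (2E)-4-[3-(benzyloxy)-4-methoxyphenyl]-3-[(4S)-2,2-dimethyl-1,3-dioxolan-4-yl]but-2-en-1-ol, via benzylzinc chloride 7 (not isolated)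
Conditions: 6, Zn dust, LiCl, THF, rt; then 5, Pd(OAc)2 (cat.), SPhos (cat.), THF, rt
Reagents that add atoms: none
Why: Negishi sp2–sp3 coupling of the benzylic zinc reagent should proceed with retention of the alkene geometry, so that the benzyl group ends cis to CH2OH; organozinc halides tolerate the free hydroxyl.

Step 5
Reactants: 8 (2E)-4-[3-(benzyloxy)-4-methoxyphenyl]-3-[(4S)-2,2-dimethyl-1,3-dioxolan-4-yl]but-2-en-1-ol
Product: 10 (2E,4S)-3-[3-(benzyloxy)-4-methoxybenzyl]-4,5-dihydroxypent-2-en-1-yl acetate, via acetonide acetate 9 (not isolated)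
Conditions: Ac2O, pyridine, DMAP (cat.), CH2Cl2, 0 °C → rt; evaporate; AcOH/H2O 4:1, 40 °C
Reagents that add atoms: acetic anhydride, CC(=O)OC(C)=O
Why: Acetylation of the primary allylic alcohol followed by mild acidic hydrolysis of the acetonide should free the 1,2-diol while the acetate, needed to keep this oxygen out of the key step, stays in place.

Step 6
Reactants: 10 (2E,4S)-3-[3-(benzyloxy)-4-methoxybenzyl]-4,5-dihydroxypent-2-en-1-yl acetate; 11 4-(benzyloxy)-3-bromo-5-methoxybenzaldehyde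
Product: 14 [(2S,3R,4S)-2-[4-(benzyloxy)-3-bromo-5-methoxyphenyl]-4-[3-(benzyloxy)-4-methoxybenzyl]-4-formyloxolan-3-yl]methyl acetate, via dioxolane acetal 12 (not isolated), via oxan-4-ylium zwitterion 13 (not isolated)
Conditions: BF3·OEt2 (3 equiv), MgSO4, CH2Cl2, −60 → −20 °C; Et3N, aq. NaHCO3
Reagents that add atoms: none
Why: BF3 should condense the diol with 11 to the dioxolane 12 (reversible acetalisation, either C2 epimer), which ionises at the allylic C–O bond to the (E)-oxocarbenium ion; the trisubstituted alkene attacks it in a 6-endo-trig Prins closure through a chair to give the tertiary oxan-4-yl cation 13, and a 1,2-shift of the ring CH2 (C5) from the carbinol carbon to the cationic carbon, pushed by the boron-bound oxygen, contracts the oxane to the oxolane and releases the formyl group (the closest known reaction type is the Prins–pinacol rearrangement of allylic diol acetals to 3-acyl tetrahydrofurans). In the chair the aryl group of the (E)-oxocarbenium ion and the CH2OAc group of the (E)-alkene are both equatorial, which sets C2 and C3 trans, and the shift of C5 occurs on the face of the cation that carries the ring, which leaves the benzyl group cis and the formyl group trans to CH2OAc at C4. The absolute sense comes from the (S)-carbinol centre, which is destroyed in the step: its boron-bound oxygen is expected pseudo-axial so that H and not O eclipses the benzyl group on the adjacent alkene carbon (A1,2 strain), and this exposes the alkene face that leads to (2S,3R,4S). The step needs this facial selectivity, and it needs the pinacol shift to outrun capture of the cation by the electron-rich arenes; the first rests on the A1,2 strain, the second on the oxido group directly beside the cation. A 2-oxonia-Cope route that would erase the stereochemical information is disfavoured, because it would trade the aryl-stabilised oxocarbenium ion for an unstabilised methylene oxocarbenium ion.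

Step 7
Reactants: 14 [(2S,3R,4S)-2-[4-(benzyloxy)-3-bromo-5-methoxyphenyl]-4-[3-(benzyloxy)-4-methoxybenzyl]-4-formyloxolan-3-yl]methyl acetate
Product: 16 (3S,4R,5S)-5-[4-(benzyloxy)-3-bromo-5-methoxyphenyl]-3-[3-(benzyloxy)-4-methoxybenzyl]-4-(hydroxymethyl)oxolan-3-ol, via formate 15 (not isolated)
Conditions: mCPBA, NaHCO3, CH2Cl2, 0 °C → rt; then K2CO3, MeOH, rt
Reagents that add atoms: mCPBA, OOC(=O)c1cccc(Cl)c1
Why: Baeyer–Villiger oxidation of the α-quaternary aldehyde should move the fully substituted C4 to oxygen with retention, giving the tertiary formate, and methanolysis in the same flask removes formate and acetate to leave OH trans to CH2OH.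

Step 8
Reactants: 5 (2Z)-3-[(4R)-2,2-dimethyl-1,3-dioxolan-4-yl]-3-iodoprop-2-en-1-ol; 17 1-(benzyloxy)-4-(chloromethyl)-2-methoxybenzene
Product: 19 (2E)-4-[4-(benzyloxy)-3-methoxyphenyl]-3-[(4S)-2,2-dimethyl-1,3-dioxolan-4-yl]but-2-en-1-ol, via benzylzinc chloride 18 (not isolated)
Conditions: 17, Zn dust, LiCl, THF, rt; then 5, Pd(OAc)2 (cat.), SPhos (cat.), THF, rt
Reagents that add atoms: none
Why: The same Negishi coupling as in step 4 should deliver the vanillyl-type benzyl group with retention of the alkene geometry.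

Step 9
Reactants: 19 (2E)-4-[4-(benzyloxy)-3-methoxyphenyl]-3-[(4S)-2,2-dimethyl-1,3-dioxolan-4-yl]but-2-en-1-ol
Product: 21 (2E,4S)-3-[4-(benzyloxy)-3-methoxybenzyl]-4,5-dihydroxypent-2-en-1-yl acetate, via acetonide acetate 20 (not isolated)
Conditions: Ac2O, pyridine, DMAP (cat.), CH2Cl2, 0 °C → rt; evaporate; AcOH/H2O 4:1, 40 °C
Reagents that add atoms: acetic anhydride, CC(=O)OC(C)=O
Why: Acetylation and acetonide hydrolysis should proceed as in step 5.

Step 10
Reactants: 21 (2E,4S)-3-[4-(benzyloxy)-3-methoxybenzyl]-4,5-dihydroxypent-2-en-1-yl acetate; 11 4-(benzyloxy)-3-bromo-5-methoxybenzaldehyde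
Product: 24 [(2S,3R,4S)-2-[4-(benzyloxy)-3-bromo-5-methoxyphenyl]-4-[4-(benzyloxy)-3-methoxybenzyl]-4-formyloxolan-3-yl]methyl acetate, via dioxolane acetal 22 (not isolated), via oxan-4-ylium zwitterion 23 (not isolated)
Conditions: BF3·OEt2 (3 equiv), MgSO4, CH2Cl2, −60 → −20 °C; Et3N, aq. NaHCO3
Reagents that add atoms: none
Why: The same Prins–pinacol ring contraction as in step 6 should set the C3 and C4 configurations, which are carried unchanged into the tetralin, by the same chair transition state.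

Step 11
Reactants: 24 [(2S,3R,4S)-2-[4-(benzyloxy)-3-bromo-5-methoxyphenyl]-4-[4-(benzyloxy)-3-methoxybenzyl]-4-formyloxolan-3-yl]methyl acetate
Product: 26 (3S,4R,5S)-5-[4-(benzyloxy)-3-bromo-5-methoxyphenyl]-3-[4-(benzyloxy)-3-methoxybenzyl]-4-(hydroxymethyl)oxolan-3-ol, via formate 25 (not isolated)
Conditions: mCPBA, NaHCO3, CH2Cl2, 0 °C → rt; then K2CO3, MeOH, rt
Reagents that add atoms: mCPBA, OOC(=O)c1cccc(Cl)c1
Why: Baeyer–Villiger oxidation with retention and methanolysis should proceed as in step 7.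

Step 12
Reactants: 26 (3S,4R,5S)-5-[4-(benzyloxy)-3-bromo-5-methoxyphenyl]-3-[4-(benzyloxy)-3-methoxybenzyl]-4-(hydroxymethyl)oxolan-3-ol
Product: 27 (2S,3S,4S)-6-(benzyloxy)-4-[4-(benzyloxy)-3-bromo-5-methoxyphenyl]-2,3-bis(hydroxymethyl)-7-methoxy-1,2,3,4-tetrahydronaphthalen-2-ol
Conditions: BF3·OEt2, CH2Cl2, −20 → 0 °C
Reagents that add atoms: none
Why: Ionisation of the benzylic C–O bond of the oxolane and intramolecular Friedel–Crafts alkylation of the vanillyl ring para to its methoxy group (the olivil-to-cycloolivil rearrangement) should close the tetralin with the aryl group trans to the neighbouring CH2OH, the two carbinol-side stereocentres being untouched.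

Step 13
Reactants: 16 (3S,4R,5S)-5-[4-(benzyloxy)-3-bromo-5-methoxyphenyl]-3-[3-(benzyloxy)-4-methoxybenzyl]-4-(hydroxymethyl)oxolan-3-ol; 27 (2S,3S,4S)-6-(benzyloxy)-4-[4-(benzyloxy)-3-bromo-5-methoxyphenyl]-2,3-bis(hydroxymethyl)-7-methoxy-1,2,3,4-tetrahydronaphthalen-2-ol
Product: 29 tetra-O-benzyl ether of the target (5,5′-linked biaryl), via pinacol boronate 28 (not isolated)
Conditions: 16, B2pin2, Pd(dppf)Cl2, KOAc, 1,4-dioxane, 90 °C; then 27, SPhos Pd G3, aq. K3PO4, 80 °C
Reagents that add atoms: none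
Why: One-pot Miyaura borylation and Suzuki–Miyaura coupling should join the two aryl bromides at the positions ortho to the benzyloxy groups; free hydroxyl groups are tolerated and no stereocentre is involved.

Step 14
Reactants: 29 tetra-O-benzyl ether of the target
Product: 30 target CNP0252244.1
Conditions: H2 (1 atm), 10% Pd/C, EtOAc/MeOH, rt, stopped at full debenzylation
Reagents that add atoms: none
Why: Hydrogenolysis of the four aryl benzyl ethers should be much faster than cleavage of the benzylic oxolane C–O bond and leaves all stereocentres untouched.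

**Compound list**
1 | (R)-2,2-dimethyl-1,3-dioxolane-4-carbaldehyde | O=C[C@H]1COC(C)(C)O1 | starting material
2 | (4S)-4-ethynyl-2,2-dimethyl-1,3-dioxolane | C#C[C@H]1COC(C)(C)O1 | intermediate
3 | 3-[(4S)-2,2-dimethyl-1,3-dioxolan-4-yl]prop-2-yn-1-ol | OCC#C[C@H]1COC(C)(C)O1 | intermediate
4 | sodium alkenylalanate (cyclic oxa-aluminacycle, two 2-methoxyethoxy ligands) | [Na+].COCCO[Al-]1(OCCOC)OCC=C1[C@H]2COC(C)(C)O2 | intermediate (not isolated)
5 | (2Z)-3-[(4R)-2,2-dimethyl-1,3-dioxolan-4-yl]-3-iodoprop-2-en-1-ol | OC/C=C(\I)[C@H]1COC(C)(C)O1 | intermediate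
6 | 2-(benzyloxy)-4-(chloromethyl)-1-methoxybenzene | COc1ccc(CCl)cc1OCc1ccccc1 | starting material
7 | [3-(benzyloxy)-4-methoxybenzyl]zinc chloride | COc1ccc(C[Zn]Cl)cc1OCc1ccccc1 | intermediate (not isolated)
8 | (2E)-4-[3-(benzyloxy)-4-methoxyphenyl]-3-[(4S)-2,2-dimethyl-1,3-dioxolan-4-yl]but-2-en-1-ol | OC/C=C(\Cc1ccc(OC)c(OCc2ccccc2)c1)[C@H]1COC(C)(C)O1 | intermediate
9 | (2E)-4-[3-(benzyloxy)-4-methoxyphenyl]-3-[(4S)-2,2-dimethyl-1,3-dioxolan-4-yl]but-2-en-1-yl acetate | CC(=O)OC/C=C(\Cc1ccc(OC)c(OCc2ccccc2)c1)[C@H]1COC(C)(C)O1 | intermediate (not isolated)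
10 | (2E,4S)-3-[3-(benzyloxy)-4-methoxybenzyl]-4,5-dihydroxypent-2-en-1-yl acetate | CC(=O)OC/C=C(\Cc1ccc(OC)c(OCc2ccccc2)c1)[C@H](O)CO | intermediate
11 | 4-(benzyloxy)-3-bromo-5-methoxybenzaldehyde | O=Cc1cc(OC)c(OCc2ccccc2)c(Br)c1 | starting material
12 | (4S)-2-aryl-4-alkenyl-1,3-dioxolane from 10 and 11 (both C2 epimers) | CC(=O)OC/C=C(\Cc1ccc(OC)c(OCc2ccccc2)c1)[C@H]1COC(c2cc(OC)c(OCc3ccccc3)c(Br)c2)O1 | intermediate (not isolated)
13 | (2S,3R,5S)-3-(acetoxymethyl)-2-aryl-4-benzyl-5-(trifluoroboranuidyloxy)oxan-4-ylium zwitterion | O1[C@H](c2cc(OC)c(OCc3ccccc3)c(Br)c2)[C@@H](COC(C)=O)[C+](Cc2ccc(OC)c(OCc3ccccc3)c2)[C@H](O[B-](F)(F)F)C1 | intermediate (not isolated)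
14 | [(2S,3R,4S)-2-[4-(benzyloxy)-3-bromo-5-methoxyphenyl]-4-[3-(benzyloxy)-4-methoxybenzyl]-4-formyloxolan-3-yl]methyl acetate | COc1ccc(C[C@@]2(C=O)CO[C@H](c3cc(OC)c(OCc4ccccc4)c(Br)c3)[C@H]2COC(C)=O)cc1OCc1ccccc1 | intermediate
15 | tertiary formate of the acetate of 16 | COc1ccc(C[C@@]2(OC=O)CO[C@H](c3cc(OC)c(OCc4ccccc4)c(Br)c3)[C@H]2COC(C)=O)cc1OCc1ccccc1 | intermediate (not isolated)
16 | (3S,4R,5S)-5-[4-(benzyloxy)-3-bromo-5-methoxyphenyl]-3-[3-(benzyloxy)-4-methoxybenzyl]-4-(hydroxymethyl)oxolan-3-ol | COc1ccc(C[C@@]2(O)CO[C@H](c3cc(OC)c(OCc4ccccc4)c(Br)c3)[C@H]2CO)cc1OCc1ccccc1 | intermediate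
17 | 1-(benzyloxy)-4-(chloromethyl)-2-methoxybenzene | COc1cc(CCl)ccc1OCc1ccccc1 | starting material
18 | [4-(benzyloxy)-3-methoxybenzyl]zinc chloride | COc1cc(C[Zn]Cl)ccc1OCc1ccccc1 | intermediate (not isolated)
19 | (2E)-4-[4-(benzyloxy)-3-methoxyphenyl]-3-[(4S)-2,2-dimethyl-1,3-dioxolan-4-yl]but-2-en-1-ol | OC/C=C(\Cc1ccc(OCc2ccccc2)c(OC)c1)[C@H]1COC(C)(C)O1 | intermediate
20 | (2E)-4-[4-(benzyloxy)-3-methoxyphenyl]-3-[(4S)-2,2-dimethyl-1,3-dioxolan-4-yl]but-2-en-1-yl acetate | CC(=O)OC/C=C(\Cc1ccc(OCc2ccccc2)c(OC)c1)[C@H]1COC(C)(C)O1 | intermediate (not isolated)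
21 | (2E,4S)-3-[4-(benzyloxy)-3-methoxybenzyl]-4,5-dihydroxypent-2-en-1-yl acetate | CC(=O)OC/C=C(\Cc1ccc(OCc2ccccc2)c(OC)c1)[C@H](O)CO | intermediate
22 | (4S)-2-aryl-4-alkenyl-1,3-dioxolane from 21 and 11 (both C2 epimers) | CC(=O)OC/C=C(\Cc1ccc(OCc2ccccc2)c(OC)c1)[C@H]1COC(c2cc(OC)c(OCc3ccccc3)c(Br)c2)O1 | intermediate (not isolated)
23 | (2S,3R,5S)-oxan-4-ylium zwitterion, vanillyl series | O1[C@H](c2cc(OC)c(OCc3ccccc3)c(Br)c2)[C@@H](COC(C)=O)[C+](Cc2ccc(OCc3ccccc3)c(OC)c2)[C@H](O[B-](F)(F)F)C1 | intermediate (not isolated)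
24 | [(2S,3R,4S)-2-[4-(benzyloxy)-3-bromo-5-methoxyphenyl]-4-[4-(benzyloxy)-3-methoxybenzyl]-4-formyloxolan-3-yl]methyl acetate | COc1cc(C[C@@]2(C=O)CO[C@H](c3cc(OC)c(OCc4ccccc4)c(Br)c3)[C@H]2COC(C)=O)ccc1OCc1ccccc1 | intermediate
25 | tertiary formate of the acetate of 26 | COc1cc(C[C@@]2(OC=O)CO[C@H](c3cc(OC)c(OCc4ccccc4)c(Br)c3)[C@H]2COC(C)=O)ccc1OCc1ccccc1 | intermediate (not isolated)
26 | (3S,4R,5S)-5-[4-(benzyloxy)-3-bromo-5-methoxyphenyl]-3-[4-(benzyloxy)-3-methoxybenzyl]-4-(hydroxymethyl)oxolan-3-ol | COc1cc(C[C@@]2(O)CO[C@H](c3cc(OC)c(OCc4ccccc4)c(Br)c3)[C@H]2CO)ccc1OCc1ccccc1 | intermediate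
27 | (2S,3S,4S)-6-(benzyloxy)-4-[4-(benzyloxy)-3-bromo-5-methoxyphenyl]-2,3-bis(hydroxymethyl)-7-methoxy-1,2,3,4-tetrahydronaphthalen-2-ol | Brc1cc([C@H]2c3cc(OCc4ccccc4)c(OC)cc3C[C@@](O)(CO)[C@@H]2CO)cc(OC)c1OCc1ccccc1 | intermediate
28 | pinacol boronate of 16 (Bpin in place of Br) | COc1ccc(C[C@@]2(O)CO[C@H](c3cc(OC)c(OCc4ccccc4)c(B4OC(C)(C)C(C)(C)O4)c3)[C@H]2CO)cc1OCc1ccccc1 | intermediate (not isolated)
29 | tetra-O-benzyl ether of the target: (2S,3R,4S)-oxolane and (1S,2S,3S)-tetralin joined through the 5,5′-biaryl bond | COc1ccc(C[C@@]2(O)CO[C@H](c3cc(OC)c(OCc7ccccc7)c(-c4cc([C@H]5c6cc(OCc7ccccc7)c(OC)cc6C[C@@](O)(CO)[C@@H]5CO)cc(OC)c4OCc8ccccc8)c3)[C@H]2CO)cc1OCc9ccccc9 | intermediate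
30 | CNP0252244.1 | COc1ccc(C[C@@]2(O)CO[C@H](c3cc(OC)c(O)c(-c4cc([C@H]5c6cc(O)c(OC)cc6C[C@@](O)(CO)[C@@H]5CO)cc(OC)c4O)c3)[C@H]2CO)cc1O | target

**Summary.** Total step count: 14. Longest linear sequence: 10 steps (steps 1–3, 8–14).

**Steps most likely to fail**

Step 6 (and its twin, step 10). Both chair arrangements of the carbinol centre may be populated in the Prins closure, so that the two faces of the alkene are poorly differentiated and enantiomeric purity is lost; the relative configuration is not affected. Fallback by resolution instead of substrate control: setting out from 16, the primary hydroxyl is esterified selectively with (S)-O-methylmandelic acid (DCC, DMAP, CH2Cl2) to give the O-methylmandelate F1. Its diastereomers are separated by chromatography or crystallisation, and K2CO3 in MeOH returns stereochemically pure 16.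

Step 7 (and its twin, step 11). In the Criegee adduct of the hindered aldehyde, hydrogen may migrate instead of the quaternary carbon, which would give the carboxylic acid and not the formate. Fallback through a methyl ketone, where only the tertiary group can compete with methyl: setting out from 14, MeLi/CeCl3 (THF, −78 °C) adds to the aldehyde in the presence of the acetate to give the secondary alcohol F2. Dess–Martin oxidation gives the methyl ketone F3. Buffered CF3CO3H (Na2HPO4, CH2Cl2) effects Baeyer–Villiger oxidation with retention to the diacetate F4, and K2CO3 in MeOH cleaves both acetates to return to 16.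

Step 12. The benzylic C–O bond may ionise sluggishly because the bromo and flanked benzyloxy groups weaken the donor, while the free tertiary 1,2-diol ionises or rearranges instead, or the cation may simply be recaptured by the primary hydroxyl without C–C bond formation. Fallback by changing the order so that no tertiary alcohol is present during the arylation: setting out from 24, SnCl4 (CH2Cl2, −40 → 0 °C) opens the oxolane and closes the tetralin to give the tetralin aldehyde F5. mCPBA/NaHCO3 converts the formyl group with retention to the tetralin formate F6 (not isolated), and K2CO3 in MeOH cleaves formate and acetate to arrive at 27.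

**Further compounds**
F1 | step 6 | (S)-O-methylmandelate of the primary alcohol of 16 | COc1ccc(C[C@@]2(O)CO[C@H](c3cc(OC)c(OCc4ccccc4)c(Br)c3)[C@H]2COC(=O)[C@@H](OC)c5ccccc5)cc1OCc1ccccc1
F2 | step 7 | [(2S,3R,4S)-2-aryl-4-benzyl-4-(1-hydroxyethyl)oxolan-3-yl]methyl acetate from 14 (carbinol epimers) | COc1ccc(C[C@@]2(C(C)O)CO[C@H](c3cc(OC)c(OCc4ccccc4)c(Br)c3)[C@H]2COC(C)=O)cc1OCc1ccccc1
F3 | step 7 | [(2S,3R,4S)-4-acetyl-2-aryl-4-benzyloxolan-3-yl]methyl acetate | COc1ccc(C[C@@]2(C(C)=O)CO[C@H](c3cc(OC)c(OCc4ccccc4)c(Br)c3)[C@H]2COC(C)=O)cc1OCc1ccccc1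
F4 | step 7 | diacetate of 16 (tertiary and primary acetate) | COc1ccc(C[C@@]2(OC(C)=O)CO[C@H](c3cc(OC)c(OCc4ccccc4)c(Br)c3)[C@H]2COC(C)=O)cc1OCc1ccccc1
F5 | step 12 | tetralin aldehyde: [(1S,2R,3S)-7-(benzyloxy)-1-aryl-3-formyl-3-(hydroxymethyl)-6-methoxy-1,2,3,4-tetrahydronaphthalen-2-yl]methyl acetate | Brc1cc([C@H]2c3cc(OCc4ccccc4)c(OC)cc3C[C@@](C=O)(CO)[C@@H]2COC(C)=O)cc(OC)c1OCc1ccccc1
F6 | step 12 | tetralin formate (tertiary formate in place of the formyl group of F5) | Brc1cc([C@H]2c3cc(OCc4ccccc4)c(OC)cc3C[C@@](OC=O)(CO)[C@@H]2COC(C)=O)cc(OC)c1OCc1ccccc1
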